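**Strategy.** The synthesis rests on opening the tetrahydropyran (ring oxygen bridging C6 and C10) back to a 2,5-disubstituted furan: C6–C9 are the four furan carbons and C10 is an (R)-configured furyl carbinol. One oxidative ring expansion (step 6) converts this furan into the six-membered pyranone, forming the O–C6 bond and leaving a C9 ketone and a C7=C8 alkene at the carbons that later carry bromine and chlorine. The precursor is an (R)-furyl carbinol with a C12 silyl ether and a C4 pivalate, made by asymmetric transfer hydrogenation of the corresponding furyl ketone. Chain numbering runs from the alkyne CH (C1) to the ethyl terminus (C15).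

Key step: step 6

Remark: hemiketal 11 is drawn as the anomer expected to predominate (axial C6–OH); both anomers converge on the same oxocarbenium ion in step 7.

**Step 1**
Reactants: 1 methyl 3-hydroxypropanoate
Product: 2 methyl 3-[(tert-butyldiphenylsilyl)oxy]propanoate
Conditions: t-BuPh2SiCl, imidazole, CH2Cl2, 0 °C → rt
Reagents that add atoms: tert-butyl(chloro)diphenylsilane, CC(C)(C)[Si](Cl)(c1ccccc1)c1ccccc1
Why: Imidazole-promoted silylation of an unhindered primary alcohol, giving a silyl ether that tolerates the organolithium, formic acid, trifluoroacetic acid and phosphine–tetrahalomethane conditions used later.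

**Step 2**
Reactants: 2 methyl 3-[(tert-butyldiphenylsilyl)oxy]propanoate
Product: 3 N-methoxy-N-methyl-3-[(tert-butyldiphenylsilyl)oxy]propanamide
Conditions: MeNH(OMe)·HCl, i-PrMgCl, THF, −20 → 0 °C
Reagents that add atoms: N,O-dimethylhydroxylamine hydrochloride, CNOC.Cl
Why: Weinreb amide synthesis by aminolysis of the methyl ester with the chloromagnesium amide formed in the flask, which at low temperature is faster than β-elimination of the silyloxy group.

**Step 3**
Reactants: 4 2-(furan-2-yl)ethan-1-ol; 3 N-methoxy-N-methyl-3-[(tert-butyldiphenylsilyl)oxy]propanamide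
Product: 6 1-[5-(2-hydroxyethyl)furan-2-yl]-3-[(tert-butyldiphenylsilyl)oxy]propan-1-one, via dilithio alkoxide 5 (not isolated)
Conditions: 4, n-BuLi (2.1 equiv), THF, 0 °C; then 3, −78 → 0 °C
Reagents that add atoms: none
Why: Two equivalents of n-BuLi remove first the hydroxyl proton and then the proton at the free furan α-position (C9), and the 5-lithiofuran adds once to the amide because the chelated tetrahedral adduct persists until work-up (Weinreb ketone synthesis), a sequence that keeps every ester away from the organolithium.

**Step 4**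
Reactants: 6 1-[5-(2-hydroxyethyl)furan-2-yl]-3-[(tert-butyldiphenylsilyl)oxy]propan-1-one; 7 pivaloyl chloride
Product: 8 2-{5-[3-(tert-butyldiphenylsilyloxy)propanoyl]furan-2-yl}ethyl pivalate
Conditions: pyridine, DMAP (cat.), CH2Cl2, 0 °C → rt
Reagents that add atoms: none
Why: Nucleophile-catalysed acylation of the primary alcohol, placed after the carbon–carbon bond formation so that the pivalate never meets n-BuLi, and giving an ester that is orthogonal to the silyl ether.

**Step 5**
Reactants: 8 2-{5-[3-(tert-butyldiphenylsilyloxy)propanoyl]furan-2-yl}ethyl pivalate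
Product: 9 (R)-furyl carbinol 2-{5-[(1R)-3-(tert-butyldiphenylsilyloxy)-1-hydroxypropyl]furan-2-yl}ethyl pivalate
Conditions: RuCl(p-cymene)[(R,R)-TsDPEN] (1 mol %), HCO2H/Et3N (5:2), CH2Cl2, rt
Reagents that add atoms: none
Why: Noyori asymmetric transfer hydrogenation of a heteroaryl alkyl ketone, in which the furan takes the place of the aryl group in the CH–π-organised transition state so that the (R,R)-diamine catalyst delivers hydride to the face that gives the (R)-carbinol at C10.

**Step 6**
Reactants: 9 (R)-furyl carbinol
Product: 11 (2R,6S)-6-hydroxy-6-[2-(pivaloyloxy)ethyl]-2-[2-(tert-butyldiphenylsilyloxy)ethyl]-2H-pyran-3(6H)-one, via cis-ene-dione 10 (not isolated)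
Conditions: NBS (1.05 equiv), NaHCO3, THF/H2O (4:1), 0 °C
Reagents that add atoms: water, O
Why: NBS delivers electrophilic bromine to the electron-rich 2,5-dialkylfuran, water is captured at the opposite α-carbon and loss of HBr unmasks the cis-ene-1,4-dione 10, in which C6 and C9 are both ketones. The C10 hydroxyl then adds to the C6 ketone in a 6-exo-trig hemiketalisation that forms the O–C6 bond and closes the pyranone ring; this is the Achmatowicz rearrangement, well established for 2,5-disubstituted furyl carbinols. The one new stereocentre, the C6 hemiketal carbon, is under thermodynamic control (anomeric preference for an axial hydroxyl, C5 chain equatorial) and is removed again in step 7, so its ratio does not matter. The step needs chemoselective oxidation of the furan beside a secondary alcohol, a silyl ether and an ester, which the substrate secures because the furan is by far its most nucleophilic site towards one equivalent of NBS at 0 °C while NaHCO3 scavenges HBr. No bond to the C10 carbon is made or broken, so the (R) configuration from step 5 passes into the ring unchanged.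

**Step 7**
Reactants: 11 pyranone hemiketal
Product: 13 2,6-cis-dihydropyranone (6S,10R) carrying the C9 ketone and the C7=C8 alkene, via oxocarbenium trifluoroacetate 12 (not isolated)
Conditions: Et3SiH, CF3CO2H, CH2Cl2, −40 °C
Reagents that add atoms: none
Why: Kishi-type reductive deoxygenation (ionic hydrogenation) of the hemiketal: CF3CO2H ionises C6–OH to the ring oxocarbenium ion 12, whose half-chair holds the C10 side chain pseudo-equatorial, and Et3SiH delivers hydride to C6 along the axial trajectory, so that the C5 chain ends up equatorial and cis to the C11 chain (6S).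

**Step 8**
Reactants: 13 2,6-cis-dihydropyranone
Product: 14 allylic alcohol (6S,9S,10R) bearing C9–OH trans to the C11 chain
Conditions: NaBH4, CeCl3·7H2O, MeOH, −78 °C
Reagents that add atoms: none
Why: Luche 1,2-reduction of the enone, in which hydride attacks C9 axially from the face of the two side chains (staggered to C10–H), so that the new hydroxyl is pseudo-equatorial and trans to the C11 chain.

**Step 9**
Reactants: 14 allylic alcohol
Product: 15 epoxy alcohol (6S,7S,8R,9R,10R) bearing the C7–C8 epoxide cis to C9–OH
Conditions: mCPBA, CH2Cl2, 0 °C → rt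
Reagents that add atoms: 3-chloroperoxybenzoic acid, OOC(=O)c1cccc(Cl)c1
Why: Henbest hydroxyl-directed epoxidation: hydrogen bonding to the pseudo-equatorial allylic C9–OH guides the peracid to the C7=C8 face syn to that hydroxyl, so both epoxide C–O bonds lie trans to the two side chains, an orientation at C7 that nucleophilic epoxidation of enone 13 is not expected to give because nucleophiles attack C7 axially on the side-chain face.

**Step 10**
Reactants: 15 epoxy alcohol
Product: 16 epoxy ketone (6S,7S,8S,10R)
Conditions: Dess–Martin periodinane, CH2Cl2, rt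
Reagents that add atoms: none
Why: Dess–Martin oxidation of the secondary alcohol under near-neutral conditions that leave the epoxide, the silyl ether and the ester intact, the C9 centre being given up on purpose after it has served as the directing group and set again in step 13.

**Step 11**
Reactants: 16 epoxy ketone
Product: 18 β-hydroxy ketone (6S,7R,10R) bearing C7–OH trans to the C5 chain, via α-phenylselanyl ketone 17 (not isolated)
Conditions: PhSeSePh, NaBH4, EtOH, rt; AcOH; then 16, 0 °C
Reagents that add atoms: none
Why: Organoselenium-mediated reductive cleavage of an α,β-epoxy ketone: phenylselenolate opens the epoxide at C8 (α to the carbonyl), a second selenolate removes selenium from 17 to give the enol and then the ketone, and because the C7–O bond is never broken the C7 hydroxyl keeps its equatorial configuration while the C10–O bond and the pivalate are inert to this soft nucleophile.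

**Step 12**
Reactants: 18 β-hydroxy ketone
Product: 19 triethylsilyl ether of 18 (6S,7R,10R)
Conditions: Et3SiCl, imidazole, CH2Cl2, 0 °C
Reagents that add atoms: chlorotriethylsilane, CC[Si](Cl)(CC)CC
Why: Silylation of the secondary alcohol under mildly basic conditions that do not trigger β-elimination of the β-oxygenated ketone, which differentiates the C7 oxygen from the C9 oxygen with a group removable beside the tert-butyldiphenylsilyl ether.

**Step 13**
Reactants: 19 silyloxy ketone
Product: 20 alcohol (6S,7R,9S,10R) bearing equatorial C9–OH trans to the C11 chain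
Conditions: NaBH4, MeOH, −40 °C
Reagents that add atoms: none
Why: Borohydride reduction of a conformationally fixed tetrahydropyranone whose three substituents are all equatorial, where the small hydride attacks C9 axially from the side-chain face and so gives the equatorial alcohol.

**Step 14**
Reactants: 20 alcohol
Product: 21 bromide (6S,7R,9R,10R) bearing axial C9–Br cis to the C11 chain
Conditions: CBr4, (n-C8H17)3P, toluene, 70 °C
Reagents that add atoms: tetrabromomethane, BrC(Br)(Br)Br
Why: Appel-type deoxybromination with a trialkylphosphine, in which bromide displaces the phosphorus-activated equatorial C9 oxygen by SN2 with inversion so that bromine arrives axial, an equatorial leaving group having no anti-periplanar hydrogen for E2 elimination.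

**Step 15**
Reactants: 21 bromide
Product: 22 bromo alcohol (6S,7R,9R,10R) bearing free equatorial C7–OH
Conditions: PPTS (cat.), MeOH/CH2Cl2, 0 °C → rt
Reagents that add atoms: none
Why: Acid-catalysed methanolysis of the secondary triethylsilyl ether, which is far more labile than the primary tert-butyldiphenylsilyl ether, the pivalate or the secondary bromide.

**Step 16**
Reactants: 22 bromo alcohol
Product: 23 bromo chloride (6S,7S,9R,10R) bearing axial C7–Cl and axial C9–Br
Conditions: CCl4, (n-C8H17)3P, toluene, 80 °C
Reagents that add atoms: tetrachloromethane, ClC(Cl)(Cl)Cl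
Why: Appel-type deoxychlorination, in which chloride displaces the phosphorus-activated equatorial C7 oxygen by SN2 with inversion, placing chlorine axial and cis to the C5 chain and completing the all-cis tetrasubstituted ring.

**Step 17**
Reactants: 23 bromo chloride
Product: 24 C12 primary alcohol (6S,7S,9R,10R)
Conditions: HF·pyridine, pyridine, THF, 0 °C → rt
Reagents that add atoms: none
Why: Fluoride-mediated cleavage of the primary silyl ether under buffered, weakly acidic conditions that neither eliminate the axial halides nor hydrolyse the pivalate.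

**Step 18**
Reactants: 24 C12 primary alcohol
Product: 25 C12 aldehyde (6S,7S,9R,10R)
Conditions: Dess–Martin periodinane, CH2Cl2, 0 °C → rt
Reagents that add atoms: none
Why: Dess–Martin oxidation gives the β-alkoxy aldehyde without base, so neither retro-oxa-Michael opening of the ring nor elimination of the halides is expected, and the aldehyde is used at once.

**Step 19**
Reactants: 25 C12 aldehyde; 26 propyltriphenylphosphonium bromide
Product: 29 (12E)-alkenyl bromide (6S,7S,9R,10R,12E), via lithium betaine 27 (not isolated), via β-oxido ylide 28 (not isolated)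
Conditions: 26, PhLi, THF, 0 °C; 25, −78 °C; PhLi, −78 → −30 °C; BrCF2CF2Br, −78 °C → rt
Reagents that add atoms: 1,2-dibromo-1,1,2,2-tetrafluoroethane, FC(F)(Br)C(F)(F)Br
Why: α-Bromination of a β-oxido phosphonium ylide (Wittig–Schlosser manifold): the propylidene ylide adds to the aldehyde, one further equivalent of PhLi deprotonates the betaine at the phosphorus-bearing carbon, and electrophilic bromination of that carbon followed by loss of Ph3P=O gives the trisubstituted alkenyl bromide, a sequence known to favour bromine trans to the aldehyde-derived chain (12E) and run with exactly one equivalent of PhLi at low temperature to spare the pivalate and the ring halides.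

**Step 20**
Reactants: 29 (12E)-alkenyl bromide
Product: 30 C4 primary alcohol (6S,7S,9R,10R,12E)
Conditions: i-Bu2AlH, CH2Cl2, −78 °C
Reagents that add atoms: none
Why: Reductive cleavage of the pivalate by hydride addition to the ester carbonyl at −78 °C, conditions under which alkenyl and alkyl halides are not reduced.

**Step 21**
Reactants: 30 C4 primary alcohol
Product: 31 C4 aldehyde (6S,7S,9R,10R,12E)
Conditions: Dess–Martin periodinane, CH2Cl2, 0 °C → rt
Reagents that add atoms: none
Why: Dess–Martin oxidation of the primary alcohol to the β-alkoxy aldehyde under non-basic conditions compatible with the alkenyl bromide and the axial halides.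

**Step 22**
Reactants: 31 C4 aldehyde; 32 1,3-bis(triisopropylsilyl)prop-1-yne
Product: 34 C1-triisopropylsilyl (3Z)-enyne (3Z,6S,7S,9R,10R,12E), via β-silyl lithium alkoxide 33 (not isolated)
Conditions: 32, n-BuLi, THF, −20 °C; then 31, −78 °C → rt
Reagents that add atoms: none
Why: Peterson olefination with the lithiated bis-silylpropyne, where addition to the aldehyde gives the β-silyl alkoxide and its syn-elimination of silanolate is steered by the bulky triisopropylsilyl groups towards the (Z)-enyne, the stabilised propargylic anion being too weak a base at −78 °C to eliminate the ring halides or exchange the alkenyl bromide.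

**Step 23**
Reactants: 34 C1-triisopropylsilyl (3Z)-enyne
Product: 35 target (2R,3R,5S,6S)-3-bromo-2-[(2E)-3-bromopent-2-en-1-yl]-5-chloro-6-[(2Z)-pent-2-en-4-yn-1-yl]oxane
Conditions: n-Bu4NF, THF, 0 °C
Reagents that add atoms: none
Why: Fluoride-induced protodesilylation of the alkynyl C–Si bond, which is fast at 0 °C and leaves the enyne geometry, the alkenyl bromide and the secondary halides untouched.

**Compound list**

1 | methyl 3-hydroxypropanoate | COC(=O)CCO | starting material
2 | methyl 3-[(tert-butyldiphenylsilyl)oxy]propanoate | COC(=O)CCO[Si](c1ccccc1)(c1ccccc1)C(C)(C)C | intermediate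
3 | N-methoxy-N-methyl-3-[(tert-butyldiphenylsilyl)oxy]propanamide | CON(C)C(=O)CCO[Si](c1ccccc1)(c1ccccc1)C(C)(C)C | intermediate
4 | 2-(furan-2-yl)ethan-1-ol | OCCc1ccco1 | starting material
5 | lithium 2-(5-lithiofuran-2-yl)ethoxide (not isolated) | [Li]OCCc1ccc([Li])o1 | intermediate
6 | 1-[5-(2-hydroxyethyl)furan-2-yl]-3-[(tert-butyldiphenylsilyl)oxy]propan-1-one | OCCc1ccc(C(=O)CCO[Si](c2ccccc2)(c2ccccc2)C(C)(C)C)o1 | intermediate
7 | pivaloyl chloride | CC(C)(C)C(Cl)=O | starting material
8 | 2-{5-[3-(tert-butyldiphenylsilyloxy)propanoyl]furan-2-yl}ethyl pivalate | CC(C)(C)C(=O)OCCc1ccc(C(=O)CCO[Si](c2ccccc2)(c2ccccc2)C(C)(C)C)o1 | intermediate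
9 | (R)-furyl carbinol, 2-{5-[(1R)-3-(tert-butyldiphenylsilyloxy)-1-hydroxypropyl]furan-2-yl}ethyl pivalate (C10 R) | CC(C)(C)[Si](c1ccccc1)(c1ccccc1)OCC[C@@H](O)c1ccc(CCOC(=O)C(C)(C)C)o1 | intermediate
10 | cis-ene-dione, (4Z,7R)-9-(tert-butyldiphenylsilyloxy)-7-hydroxy-3,6-dioxonon-4-en-1-yl pivalate (not isolated) | CC(C)(C)C(=O)OCCC(=O)/C=C\C(=O)[C@H](O)CCO[Si](c1ccccc1)(c1ccccc1)C(C)(C)C | intermediate
11 | (2R,6S)-6-hydroxy-6-[2-(pivaloyloxy)ethyl]-2-[2-(tert-butyldiphenylsilyloxy)ethyl]-2H-pyran-3(6H)-one (hemiketal at C6) | CC(C)(C)C(=O)OCC[C@]1(O)O[C@H](CCO[Si](c2ccccc2)(c2ccccc2)C(C)(C)C)C(=O)C=C1 | intermediate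
12 | ring oxocarbenium ion from 11 (O=C6 double bond, C9 ketone, 10R) as its trifluoroacetate (not isolated) | CC(C)(C)C(=O)OCCC1=[O+][C@H](CCO[Si](c2ccccc2)(c2ccccc2)C(C)(C)C)C(=O)C=C1.[O-]C(=O)C(F)(F)F | intermediate
13 | (2R,6S)-6-[2-(pivaloyloxy)ethyl]-2-[2-(tert-butyldiphenylsilyloxy)ethyl]-2H-pyran-3(6H)-one (2,6-cis; 6S,10R in chain numbering) | CC(C)(C)C(=O)OCC[C@@H]1O[C@H](CCO[Si](c2ccccc2)(c2ccccc2)C(C)(C)C)C(=O)C=C1 | intermediate
14 | allylic alcohol (6S,9S,10R): 2,6-cis-3,6-dihydro-2H-pyran-3-ol, C9–OH trans to the C11 chain, C4 O-pivalate, C12 O-TBDPS | CC(C)(C)C(=O)OCC[C@@H]1O[C@H](CCO[Si](c2ccccc2)(c2ccccc2)C(C)(C)C)[C@@H](O)C=C1 | intermediate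
15 | epoxy alcohol (6S,7S,8R,9R,10R): C7–C8 epoxide cis to C9–OH, trans to both side chains | CC(C)(C)C(=O)OCC[C@@H]1O[C@H](CCO[Si](c2ccccc2)(c2ccccc2)C(C)(C)C)[C@@H](O)[C@H]3O[C@@H]13 | intermediate
16 | epoxy ketone (6S,7S,8S,10R): C9 ketone, C7–C8 epoxide trans to both side chains | CC(C)(C)C(=O)OCC[C@@H]1O[C@H](CCO[Si](c2ccccc2)(c2ccccc2)C(C)(C)C)C(=O)[C@H]3O[C@@H]13 | intermediate
17 | α-phenylselanyl β-hydroxy ketone: C8–SePh on the side-chain face, C7–OH on the opposite face (not isolated) | CC(C)(C)C(=O)OCC[C@@H]1O[C@H](CCO[Si](c2ccccc2)(c2ccccc2)C(C)(C)C)C(=O)[C@H]([Se]c3ccccc3)[C@H]1O | intermediate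
18 | β-hydroxy ketone (6S,7R,10R): equatorial C7–OH trans to the C5 chain, C9 ketone | CC(C)(C)C(=O)OCC[C@@H]1O[C@H](CCO[Si](c2ccccc2)(c2ccccc2)C(C)(C)C)C(=O)C[C@H]1O | intermediate
19 | triethylsilyl ether of 18 (6S,7R,10R) | CC(C)(C)C(=O)OCC[C@@H]1O[C@H](CCO[Si](c2ccccc2)(c2ccccc2)C(C)(C)C)C(=O)C[C@H]1O[Si](CC)(CC)CC | intermediate
20 | alcohol (6S,7R,9S,10R): equatorial C9–OH trans to the C11 chain, C7–OSiEt3 | CC(C)(C)C(=O)OCC[C@@H]1O[C@H](CCO[Si](c2ccccc2)(c2ccccc2)C(C)(C)C)[C@@H](O)C[C@H]1O[Si](CC)(CC)CC | intermediate
21 | bromide (6S,7R,9R,10R): axial C9–Br cis to the C11 chain, C7–OSiEt3 | CC(C)(C)C(=O)OCC[C@@H]1O[C@H](CCO[Si](c2ccccc2)(c2ccccc2)C(C)(C)C)[C@H](Br)C[C@H]1O[Si](CC)(CC)CC | intermediate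
22 | bromo alcohol (6S,7R,9R,10R): free equatorial C7–OH, axial C9–Br | CC(C)(C)C(=O)OCC[C@@H]1O[C@H](CCO[Si](c2ccccc2)(c2ccccc2)C(C)(C)C)[C@H](Br)C[C@H]1O | intermediate
23 | bromo chloride (6S,7S,9R,10R): axial C7–Cl and axial C9–Br cis to the side chains, C4 O-pivalate, C12 O-TBDPS | CC(C)(C)C(=O)OCC[C@@H]1O[C@H](CCO[Si](c2ccccc2)(c2ccccc2)C(C)(C)C)[C@H](Br)C[C@@H]1Cl | intermediate
24 | C12 primary alcohol (6S,7S,9R,10R) | CC(C)(C)C(=O)OCC[C@@H]1O[C@H](CCO)[C@H](Br)C[C@@H]1Cl | intermediate
25 | C12 aldehyde (6S,7S,9R,10R) | CC(C)(C)C(=O)OCC[C@@H]1O[C@H](CC=O)[C@H](Br)C[C@@H]1Cl | intermediate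
26 | propyltriphenylphosphonium bromide | CCC[P+](c1ccccc1)(c1ccccc1)c1ccccc1.[Br-] | starting material
27 | lithium betaine: C12–OLi, C13–PPh3+ bromide (C12 and C13 configurations not defined; not isolated) | CC(C)(C)C(=O)OCC[C@@H]1O[C@H](CC(O[Li])C(CC)[P+](c2ccccc2)(c2ccccc2)c2ccccc2)[C@H](Br)C[C@@H]1Cl.[Br-] | intermediate
28 | β-oxido ylide: C12–OLi, C13=PPh3 (C12 configuration not defined; not isolated) | CC(C)(C)C(=O)OCC[C@@H]1O[C@H](CC(O[Li])C(CC)=P(c2ccccc2)(c2ccccc2)c2ccccc2)[C@H](Br)C[C@@H]1Cl | intermediate
29 | (12E)-alkenyl bromide (6S,7S,9R,10R,12E): bromine on C13 trans to C11, C4 O-pivalate | CC(C)(C)C(=O)OCC[C@@H]1O[C@H](C/C=C(/Br)CC)[C@H](Br)C[C@@H]1Cl | intermediate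
30 | C4 primary alcohol (6S,7S,9R,10R,12E) | OCC[C@@H]1O[C@H](C/C=C(/Br)CC)[C@H](Br)C[C@@H]1Cl | intermediate
31 | C4 aldehyde (6S,7S,9R,10R,12E) | O=CC[C@@H]1O[C@H](C/C=C(/Br)CC)[C@H](Br)C[C@@H]1Cl | intermediate
32 | 1,3-bis(triisopropylsilyl)prop-1-yne | CC(C)[Si](C(C)C)(C(C)C)C#CC[Si](C(C)C)(C(C)C)C(C)C | starting material
33 | β-silyl lithium alkoxide: C4–OLi, C3–Si(i-Pr)3 (C3 and C4 configurations not defined; not isolated) | CC(C)[Si](C(C)C)(C(C)C)C#CC([Si](C(C)C)(C(C)C)C(C)C)C(O[Li])C[C@@H]1O[C@H](C/C=C(/Br)CC)[C@H](Br)C[C@@H]1Cl | intermediate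
34 | C1-triisopropylsilyl (3Z)-enyne (3Z,6S,7S,9R,10R,12E) | CC(C)[Si](C(C)C)(C(C)C)C#C/C=C\C[C@@H]1O[C@H](C/C=C(/Br)CC)[C@H](Br)C[C@@H]1Cl | intermediate
35 | (2R,3R,5S,6S)-3-bromo-2-[(2E)-3-bromopent-2-en-1-yl]-5-chloro-6-[(2Z)-pent-2-en-4-yn-1-yl]oxane | C#C/C=C\C[C@@H]1O[C@H](C/C=C(/Br)CC)[C@H](Br)C[C@@H]1Cl | target

**Step count.** Total: 23 steps. Longest linear sequence: 23 steps (1 → 2 → 3 → 6 → 8 → 9 → 11 → 13 → … → 35); 4 enters at step 3, 7 at step 4, 26 at step 19 and 32 at step 22.

**Steps most likely to fail**

Step 16 (chlorination at C7). Chloride has to enter C7 along the axial path, syn to the axial bromine already at C9. The slowed substitution leaves time for the phosphorus-activated oxygen to depart with participation of the ring oxygen (retention or ring contraction) or for chloride to exchange the C9 bromide. The fallback introduces chlorine by anti addition instead of displacement. It sets out from allylic alcohol 14: phenylselanyl chloride (PhSeCl, CH2Cl2, −78 °C) should add across C7=C8 in the trans-diaxial sense, selenium at C8 on the hydroxyl face and chloride at C7 on the side-chain face, to give the chloro selenide adduct F1. Radical deselenation (Ph3SnH, AIBN, toluene, 80 °C) would give the chloro alcohol F2, which already carries the axial C7 chlorine. Deoxybromination of its equatorial C9 hydroxyl (CBr4, (n-C8H17)3P, toluene, 70 °C) comes back to the route at 23. The hindered displacement is then run with the better nucleophile against the smaller axial neighbour.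

Step 19 (bromo-olefination). The alkene geometry may erode during bromination and collapse of the β-oxido ylide. Phenyllithium may also remove HBr or HCl from the ring or attack the pivalate while the ylide is formed. The fallback builds the alkenyl bromide through boron and sets out from aldehyde 25. A boron–Wittig reaction with lithiated 1,1-bis(pinacolboryl)propane (lithium 2,2,6,6-tetramethylpiperidide, THF, 0 °C; then 25, −78 °C → rt) should give the alkenyl boronate F3, with boron cis to C11. Addition of Br2 (CH2Cl2, −78 °C) would give the vicinal dibromide F4, which is not isolated. NaOMe in MeOH (−78 → 0 °C) then induces anti elimination of boron and the C12 bromine. This inverts the geometry, places bromine trans to C11 and comes back to the route at 29.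

Step 14 (bromination at C9). The activated C9 oxygen may ionise with participation of the anti-periplanar C10–O bond, which leads to ring contraction or retention. Adventitious HBr at 70 °C may also strip the triethylsilyl ether. The fallback separates activation from substitution and sets out from alcohol 20. Sulfonylation with (CF3SO2)2O and pyridine (CH2Cl2, −20 °C) would give the C9 triflate F5, an equatorial leaving group without an anti-periplanar hydrogen. Displacement with n-Bu4NBr (toluene, rt) should proceed by SN2 with inversion well below the temperature of the phosphine method and comes back to the route at 21.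

**Further compounds**

F1 | step 16 | chloro selenide adduct: C7–Cl axial on the side-chain face, C8–SePh and C9–OH on the opposite face | CC(C)(C)C(=O)OCC[C@@H]1O[C@H](CCO[Si](c2ccccc2)(c2ccccc2)C(C)(C)C)[C@@H](O)[C@@H]([Se]c3ccccc3)[C@@H]1Cl
F2 | step 16 | chloro alcohol (6S,7S,9S,10R): axial C7–Cl, equatorial C9–OH | CC(C)(C)C(=O)OCC[C@@H]1O[C@H](CCO[Si](c2ccccc2)(c2ccccc2)C(C)(C)C)[C@@H](O)C[C@@H]1Cl
F3 | step 19 | alkenyl boronate: C13–B(pin) cis to C11, ethyl trans to C11 | CC(C)(C)C(=O)OCC[C@@H]1O[C@H](C/C=C(\B2OC(C)(C)C(C)(C)O2)CC)[C@H](Br)C[C@@H]1Cl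
F4 | step 19 | vicinal dibromide from anti addition of Br2 to F3 (C12 and C13 configurations follow from anti addition on either face; not isolated) | CC(C)(C)C(=O)OCC[C@@H]1O[C@H](CC(Br)C(Br)(CC)B2OC(C)(C)C(C)(C)O2)[C@H](Br)C[C@@H]1Cl
F5 | step 14 | C9 triflate of 20 (equatorial leaving group, C7–OSiEt3) | CC(C)(C)C(=O)OCC[C@@H]1O[C@H](CCO[Si](c2ccccc2)(c2ccccc2)C(C)(C)C)[C@@H](OS(=O)(=O)C(F)(F)F)C[C@H]1O[Si](CC)(CC)CC
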